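**Plan**

- Chroman numbering is used (O1, C2, C3, C4, C4a, C5–C8, C8a). The retrosynthesis first takes C4–H and the C3 carbinol back to the (3R,4R)-3,4-epoxide of a 2H-chromene. It then cuts the pyran ring at O1–C2 and C4–C4a (aryl 1,1-dimethylpropargyl ether), and finally the benzene ring at C7–C8, C4a–C8a and C6–C7.
- Enabling feature: the benzene ring is a 2-alkylresorcinol. The oxygens on C7 and C8a flank the C8 prenyl group, the C5 styryl group is meta to both, and C6 (and C4a before the pyran is fused) carry hydrogen. This HO/alkyl/OSi/H/R/H sequence is what a 3-substituted cyclobutenone and a siloxyalkyne give on heating.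
- Forward order: cyclobutenone (step 1) and siloxyalkyne (steps 2–3), then the benzene ring (step 4). The C7–O is pivaloylated and the C8a–OH released (steps 5–6). The O1–C2 ether and thermal pyran closure at C4a follow (steps 7–8), then epoxidation and hydride opening (steps 9–10).
- Stereochemistry: the only stereocentre, C3 (R), comes from the (R,R)-Mn(salen) epoxidation of the chromene C3=C4 bond. Hydride then enters at C4, so the C3–O bond is never broken. The E-styryl geometry comes from (E)-β-bromostyrene and is carried through.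

Key step: step 4

Assumption: the facial preference of the (R,R)-Mn(salen) catalyst known for 2,2-dimethyl-2H-chromenes (3R,4R oxide) is taken to hold for the 5,7,8-trisubstituted chromene 24; compounds marked "starting material" are taken as commercial.

**Route**

Step 1
Reactants: 1 (E)-(2-bromovinyl)benzene; 2 3-ethoxycyclobut-2-en-1-one
Product: 5 3-[(E)-styryl]cyclobut-2-en-1-one, via (E)-styryllithium 3 (not isolated), via 3-ethoxy-1-[(E)-styryl]cyclobut-2-en-1-ol 4 (not isolated)
Conditions: t-BuLi (2 equiv), Et2O, −78 °C; then 2, THF, −78 °C; then 1 M HCl, 0 °C → rt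
Reagents that add atoms: water, O
Why: Br–Li exchange should retain the E geometry, the vinyllithium should add 1,2 to the vinylogous ester, and acid should then unmask the transposed enone (Stork–Danheiser-type addition/hydrolysis, the standard entry to 3-substituted cyclobutenones).

Step 2
Reactants: 6 1-bromo-3-methylbut-2-ene (prenyl bromide); 7 ethynylmagnesium bromide
Product: 8 5-methylhex-4-en-1-yne
Conditions: CuCl (5 mol%), THF, 0 → 50 °C; excess 7; product distilled
Reagents that add atoms: none
Why: Copper(I)-catalysed coupling of an alkynyl Grignard reagent with an allylic bromide should give the skipped enyne mainly by attack at the primary terminus, and the minor SN2′ isomer should be removable by distillation.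

Step 3
Reactants: 8 5-methylhex-4-en-1-yne
Product: 11 triisopropyl[(5-methylhex-4-en-1-yn-1-yl)oxy]silane, via lithium acetylide 9 (not isolated), via lithium ynolate 10 (not isolated)
Conditions: n-BuLi, THF, −78 °C; t-BuOOLi (from t-BuOOH, LiHMDS), −78 → 0 °C; TIPSOTf, −78 °C
Reagents that add atoms: tert-butyl hydroperoxide, CC(C)(C)OO; triisopropylsilyl trifluoromethanesulfonate, CC(C)[Si](OS(=O)(=O)C(F)(F)F)(C(C)C)C(C)C
Why: Oxidation of a lithium acetylide with lithium tert-butyl peroxide should give the lithium ynolate, which the bulky silyl triflate should trap on oxygen to give an isolable TIPS ynol ether (acetylide oxidation/O-silylation).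

Step 4
Reactants: 5 3-[(E)-styryl]cyclobut-2-en-1-one; 11 triisopropyl[(5-methylhex-4-en-1-yn-1-yl)oxy]silane
Product: 16 2-(3-methylbut-2-enyl)-5-[(E)-styryl]-3-(triisopropylsilyloxy)phenol, via vinylketene 12 (not isolated), via 4-vinylcyclobutenone 13 (not isolated), via dienylketene 14 (not isolated), via cyclohexa-2,4-dienone 15 (not isolated)
Conditions: 11 (1.2 equiv), PhMe, 80 °C then 110 °C, BHT (cat.), Ar
Reagents that add atoms: none
Why: Four-electron electrocyclic opening of 5 should give vinylketene 12, whose carbonyl carbon (future C7) is attacked by the nucleophilic, prenyl-bearing carbon of the ynol ether in a regiospecific [2+2] cycloaddition that forms C7–C8 and C4a–C8a (13). A second four-electron opening gives dienylketene 14, which closes the benzene ring by a thermal disrotatory 6π-electrocyclisation (C6–C7) to dienone 15, and tautomerisation then gives phenol 16. This is a Danheiser benzannulation of a cyclobutenone with a siloxyalkyne, the established route to 2-substituted resorcinol monosilyl ethers. No stereocentre is formed (the sp3 carbon of 13 is lost on ring opening) and the E-styryl geometry is not touched. The step needs regiocontrol, which the polarisation of the ynol ether supplies by placing the prenyl group between the two oxygens and leaving them differentiated as free C7–OH and C8a–OTIPS, and it needs chemoselectivity for the alkyne over the prenyl and styryl alkenes, which the far higher ketenophilicity of the ynol ether supplies. C4a and C6 emerge unsubstituted, so C4a remains the only free position ortho to O1 for the later pyran annulation.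

Step 5
Reactants: 16 2-(3-methylbut-2-enyl)-5-[(E)-styryl]-3-(triisopropylsilyloxy)phenol
Product: 17 2-(3-methylbut-2-enyl)-5-[(E)-styryl]-3-(triisopropylsilyloxy)phenyl pivalate
Conditions: PivCl, Et3N, DMAP (cat.), CH2Cl2, 0 °C → rt
Reagents that add atoms: pivaloyl chloride, CC(C)(C)C(Cl)=O
Why: DMAP-catalysed O-acylation of the free C7 phenol should install an ester that survives fluoride, DBU and heat, makes the later benzylic epoxide less prone to ionisation, and is removed by the hydride of the last step.

Step 6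
Reactants: 17 2-(3-methylbut-2-enyl)-5-[(E)-styryl]-3-(triisopropylsilyloxy)phenyl pivalate
Product: 18 3-hydroxy-2-(3-methylbut-2-enyl)-5-[(E)-styryl]phenyl pivalate
Conditions: TBAF, AcOH (1:1), THF, 0 °C
Reagents that add atoms: none
Why: Fluoride should cleave the aryl Si–O bond selectively (aryl silyl ether deprotection), and the acetic acid buffer should keep the liberated phenol protonated so that the aryl pivalate is neither cleaved nor transferred.

Step 7
Reactants: 18 3-hydroxy-2-(3-methylbut-2-enyl)-5-[(E)-styryl]phenyl pivalate; 19 3-chloro-3-methylbut-1-yne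
Product: 20 2-(3-methylbut-2-enyl)-3-[(2-methylbut-3-yn-2-yl)oxy]-5-[(E)-styryl]phenyl pivalate
Conditions: DBU, CuCl2·2H2O (1 mol%), MeCN, 0 °C
Reagents that add atoms: none
Why: Copper-catalysed propargylic etherification of a phenol with a tertiary propargyl chloride, through a copper-bound propargyl cation equivalent, should build the hindered O1–C2 bond that an SN2 reaction could not.

Step 8
Reactants: 20 2-(3-methylbut-2-enyl)-3-[(2-methylbut-3-yn-2-yl)oxy]-5-[(E)-styryl]phenyl pivalate
Product: 24 2,2-dimethyl-8-(3-methylbut-2-enyl)-5-[(E)-styryl]-2H-chromen-7-yl pivalate, via allenyl dienone 21 (not isolated), via ortho-allenylphenol 22 (not isolated), via ortho-quinone methide 23 (not isolated)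
Conditions: o-xylene, 140 °C, BHT (cat.)
Reagents that add atoms: none
Why: Aromatic propargyl Claisen rearrangement to the only free ortho carbon (C4a, forming C4–C4a), tautomerisation, [1,5]-H shift and oxa-6π electrocyclisation (O1–C2) should give the 2,2-dimethyl-2H-chromene, the classical aryl 1,1-dimethylpropargyl ether cascade, while rearrangement toward the prenyl-bearing C8 is reversible and unproductive.

Step 9
Reactants: 24 2,2-dimethyl-8-(3-methylbut-2-enyl)-5-[(E)-styryl]-2H-chromen-7-yl pivalate
Product: 25 (3R,4R)-3,4-epoxy-2,2-dimethyl-8-(3-methylbut-2-enyl)-5-[(E)-styryl]chroman-7-yl pivalate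
Conditions: (R,R)-Mn(salen)Cl (Jacobsen catalyst, 5 mol%), 4-phenylpyridine N-oxide (20 mol%), aq NaOCl (pH 11.3 buffer), CH2Cl2, 0 °C
Reagents that add atoms: sodium hypochlorite, [Na+].[O-]Cl
Why: In the Jacobsen–Katsuki epoxidation the Mn-oxo species should oxidise the cis-disubstituted, aryl-conjugated chromene olefin much faster than the trans-stilbene or the isolated trisubstituted prenyl olefin, and the (R,R)-salen ligand should direct oxygen to the face that gives the (3R,4R)-oxide, which sets C3.

Step 10
Reactants: 25 (3R,4R)-3,4-epoxy-2,2-dimethyl-8-(3-methylbut-2-enyl)-5-[(E)-styryl]chroman-7-yl pivalate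
Product: 26 (3R)-2,2-dimethyl-8-(3-methylbut-2-enyl)-5-[(E)-styryl]chroman-3,7-diol
Conditions: LiAlH4, THF, 0 °C → rt; Rochelle salt work-up
Reagents that add atoms: none
Why: LiAlH4 should cleave the aryl pivalate and deliver hydride to the benzylic C4 of the epoxide (C3 is neopentyl and shielded by the gem-dimethyl group), so the C3–O bond and its R configuration are untouched (regioselective reductive epoxide opening with concurrent ester cleavage).

**Compound list**

1 | (E)-(2-bromovinyl)benzene | Br/C=C/c1ccccc1 | starting material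
2 | 3-ethoxycyclobut-2-en-1-one | CCOC1=CC(=O)C1 | starting material
3 | (E)-styryllithium | [Li]/C=C/c1ccccc1 | intermediate (not isolated)
4 | 3-ethoxy-1-[(E)-styryl]cyclobut-2-en-1-ol (racemic) | CCOC1=CC(O)(/C=C/c2ccccc2)C1 | intermediate (not isolated)
5 | 3-[(E)-styryl]cyclobut-2-en-1-one | O=C1C=C(/C=C/c2ccccc2)C1 | intermediate
6 | 1-bromo-3-methylbut-2-ene | CC(C)=CCBr | starting material
7 | ethynylmagnesium bromide | C#C[Mg]Br | starting material
8 | 5-methylhex-4-en-1-yne | CC(C)=CCC#C | intermediate
9 | (5-methylhex-4-en-1-yn-1-yl)lithium | [Li]C#CCC=C(C)C | intermediate (not isolated)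
10 | lithium 5-methylhex-4-en-1-yn-1-olate | [Li]OC#CCC=C(C)C | intermediate (not isolated)
11 | triisopropyl[(5-methylhex-4-en-1-yn-1-yl)oxy]silane | CC(C)=CCC#CO[Si](C(C)C)(C(C)C)C(C)C | intermediate
12 | (E)-3-methylidene-5-phenylpenta-1,4-dien-1-one (vinylketene) | O=C=CC(=C)/C=C/c1ccccc1 | intermediate (not isolated)
13 | 2-(3-methylbut-2-enyl)-4-[(E)-4-phenylbuta-1,3-dien-2-yl]-3-(triisopropylsilyloxy)cyclobut-2-en-1-one (racemic) | O=C1C(CC=C(C)C)=C(O[Si](C(C)C)(C(C)C)C(C)C)C1C(=C)/C=C/c1ccccc1 | intermediate (not isolated)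
14 | 2-(3-methylbut-2-enyl)-5-methylidene-7-phenyl-3-(triisopropylsilyloxy)hepta-1,3,6-trien-1-one (dienylketene, ketene and methylidene termini cis, 6E) | O=C=C(CC=C(C)C)/C(O[Si](C(C)C)(C(C)C)C(C)C)=C\C(=C)/C=C/c1ccccc1 | intermediate (not isolated)
15 | 2-(3-methylbut-2-enyl)-5-[(E)-styryl]-3-(triisopropylsilyloxy)cyclohexa-2,4-dien-1-one | O=C1CC(/C=C/c2ccccc2)=CC(O[Si](C(C)C)(C(C)C)C(C)C)=C1CC=C(C)C | intermediate (not isolated)
16 | 2-(3-methylbut-2-enyl)-5-[(E)-styryl]-3-(triisopropylsilyloxy)phenol | CC(C)=CCc1c(O)cc(/C=C/c2ccccc2)cc1O[Si](C(C)C)(C(C)C)C(C)C | intermediate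
17 | 2-(3-methylbut-2-enyl)-5-[(E)-styryl]-3-(triisopropylsilyloxy)phenyl pivalate | CC(C)=CCc1c(OC(=O)C(C)(C)C)cc(/C=C/c2ccccc2)cc1O[Si](C(C)C)(C(C)C)C(C)C | intermediate
18 | 3-hydroxy-2-(3-methylbut-2-enyl)-5-[(E)-styryl]phenyl pivalate | CC(C)=CCc1c(OC(=O)C(C)(C)C)cc(/C=C/c2ccccc2)cc1O | intermediate
19 | 3-chloro-3-methylbut-1-yne | CC(C)(Cl)C#C | starting material
20 | 2-(3-methylbut-2-enyl)-3-[(2-methylbut-3-yn-2-yl)oxy]-5-[(E)-styryl]phenyl pivalate | CC(C)=CCc1c(OC(=O)C(C)(C)C)cc(/C=C/c2ccccc2)cc1OC(C)(C)C#C | intermediate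
21 | 2-(3-methylbut-2-enyl)-5-(3-methylbuta-1,2-dienyl)-6-oxo-4-[(E)-styryl]cyclohexa-1,3-dien-1-yl pivalate (racemic) | O=C1C(CC=C(C)C)=C(OC(=O)C(C)(C)C)C=C(/C=C/c2ccccc2)C1C=C=C(C)C | intermediate (not isolated)
22 | 3-hydroxy-2-(3-methylbut-2-enyl)-4-(3-methylbuta-1,2-dienyl)-5-[(E)-styryl]phenyl pivalate | CC(C)=CCc1c(OC(=O)C(C)(C)C)cc(/C=C/c2ccccc2)c(C=C=C(C)C)c1O | intermediate (not isolated)
23 | 2-(3-methylbut-2-enyl)-5-(3-methylbut-2-enylidene)-6-oxo-4-[(E)-styryl]cyclohexa-1,3-dien-1-yl pivalate (ortho-quinone methide, side chain cis to C=O) | CC(C)=C/C=C1\C(=O)C(CC=C(C)C)=C(OC(=O)C(C)(C)C)C=C1/C=C/c1ccccc1 | intermediate (not isolated)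
24 | 2,2-dimethyl-8-(3-methylbut-2-enyl)-5-[(E)-styryl]-2H-chromen-7-yl pivalate | CC(C)=CCc1c(OC(=O)C(C)(C)C)cc(/C=C/c2ccccc2)c2c1OC(C)(C)C=C2 | intermediate
25 | (3R,4R)-3,4-epoxy-2,2-dimethyl-8-(3-methylbut-2-enyl)-5-[(E)-styryl]chroman-7-yl pivalate | CC(C)=CCc1c(OC(=O)C(C)(C)C)cc(/C=C/c2ccccc2)c2c1OC(C)(C)[C@@H]1O[C@H]21 | intermediate
26 | (3R)-2,2-dimethyl-8-(3-methylbut-2-enyl)-5-[(E)-styryl]chroman-3,7-diol | CC(C)=CCc1c(O)cc(/C=C/c2ccccc2)c2c1OC(C)(C)[C@H](O)C2 | target

**Step count and risks**

Total step count: 10. Longest linear sequence: 9 steps (steps 2–10, from prenyl bromide 6); the cyclobutenone branch (step 1) joins at step 4.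

Steps most likely to fail:

Step 9. The Mn-oxo species or hypochlorite may also oxidise the prenyl or stilbene double bonds. The peri styryl group may erode facial selectivity. The electron-rich benzylic epoxide may ionise during work-up. The fallback avoids any alkene oxidation; it sets out from phenol 18 and returns to the route at target 26. Phenol 18 would be O-alkylated with 3-bromo-3-methylbutan-2-one (Cs2CO3, DMF) to give the aryloxy methyl ketone F1. The methyl ketone, enolisable on one side only, would be converted to its trimethylsilyl enol ether F2 (TMSOTf, Et3N) and chlorinated with N-chlorosuccinimide to the chloromethyl ketone F3. CBS reduction with (S)-Me-oxazaborolidine and catecholborane at low temperature, with the tertiary aryloxyalkyl group as the large substituent, should give the (S)-chlorohydrin F4. K2CO3 in MeCN would close it to the (R)-epoxide F5. A Lewis acid (BF3·OEt2, CH2Cl2, −78 °C) or hexafluoroisopropanol should then promote 6-endo epoxy-arene Friedel–Crafts cyclisation of the terminal epoxide carbon onto C4a, giving the (3R)-chromanol pivalate F6 with C3 untouched. K2CO3 in MeOH would release 26.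

Step 4. The cross-conjugated dienone 5 or vinylketene 12 may oligomerise before the ynol ether captures it, and the product phenol may be acylated by ketene intermediates. The fallback builds the same 2-prenylresorcinol by directed metalation; it sets out from prenyl bromide 6 together with commercial pinosylvin [(E)-5-styrylbenzene-1,3-diol] and returns to the route at 18. Pinosylvin would be converted to its bis(methoxymethyl) ether F7 (MOMCl, i-Pr2NEt). n-BuLi in THF at 0 °C should lithiate the position between the two MOM ethers to give aryllithium F8. CuI-mediated alkylation with 6 would give the 2-prenyl bis-MOM ether F9. Brief treatment with HCl in MeOH at rt, stopped before the prenyl group cyclises onto a phenol, would give the symmetric diol 2-prenylpinosylvin F10. Because the two hydroxyls of F10 are equivalent, monoacylation with one equivalent of PivCl (Et3N, CH2Cl2, −20 °C) gives 18 directly, with recycling of diol and diester.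

Step 10. Once the C7 phenoxide is unmasked, the epoxide may ionise at C4 and undergo a 1,2-hydride shift (Meinwald-type) to the 3-ketone, whose reduction would erode the C3 configuration; hydride attack at C3 is a lesser risk. The fallback opens the epoxide by a soft SN2 nucleophile with the pivalate still in place; it sets out from 25 and returns to the route at 26. Phenylselenide (PhSeSePh, NaBH4, EtOH/THF, 0 °C) should attack C4 with inversion to give the trans hydroxy selenide F11. Radical deselenation (Bu3SnH, AIBN, PhMe, 80 °C) would give the (3R)-chromanol pivalate F6, the same compound as in the fallback for step 9. K2CO3 in MeOH would then give 26.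

**Further compounds**

F1 | step 9 | 2-(3-methylbut-2-enyl)-3-[(2-methyl-3-oxobutan-2-yl)oxy]-5-[(E)-styryl]phenyl pivalate | CC(C)=CCc1c(OC(=O)C(C)(C)C)cc(/C=C/c2ccccc2)cc1OC(C)(C)C(C)=O
F2 | step 9 | 2-(3-methylbut-2-enyl)-3-{[2-methyl-3-(trimethylsilyloxy)but-3-en-2-yl]oxy}-5-[(E)-styryl]phenyl pivalate | CC(C)=CCc1c(OC(=O)C(C)(C)C)cc(/C=C/c2ccccc2)cc1OC(C)(C)C(=C)O[Si](C)(C)C
F3 | step 9 | 3-[(4-chloro-2-methyl-3-oxobutan-2-yl)oxy]-2-(3-methylbut-2-enyl)-5-[(E)-styryl]phenyl pivalate | CC(C)=CCc1c(OC(=O)C(C)(C)C)cc(/C=C/c2ccccc2)cc1OC(C)(C)C(=O)CCl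
F4 | step 9 | 3-{[(3S)-4-chloro-3-hydroxy-2-methylbutan-2-yl]oxy}-2-(3-methylbut-2-enyl)-5-[(E)-styryl]phenyl pivalate | CC(C)=CCc1c(OC(=O)C(C)(C)C)cc(/C=C/c2ccccc2)cc1OC(C)(C)[C@H](O)CCl
F5 | step 9 | 2-(3-methylbut-2-enyl)-3-({2-[(2R)-oxiran-2-yl]propan-2-yl}oxy)-5-[(E)-styryl]phenyl pivalate | CC(C)=CCc1c(OC(=O)C(C)(C)C)cc(/C=C/c2ccccc2)cc1OC(C)(C)[C@H]1CO1
F6 | step 9 | (3R)-3-hydroxy-2,2-dimethyl-8-(3-methylbut-2-enyl)-5-[(E)-styryl]chroman-7-yl pivalate | CC(C)=CCc1c(OC(=O)C(C)(C)C)cc(/C=C/c2ccccc2)c2c1OC(C)(C)[C@H](O)C2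
F7 | step 4 | (E)-1,3-bis(methoxymethoxy)-5-styrylbenzene | COCOc1cc(OCOC)cc(/C=C/c2ccccc2)c1
F8 | step 4 | {2,6-bis(methoxymethoxy)-4-[(E)-styryl]phenyl}lithium | COCOc1cc(/C=C/c2ccccc2)cc(OCOC)c1[Li]
F9 | step 4 | 1,3-bis(methoxymethoxy)-2-(3-methylbut-2-enyl)-5-[(E)-styryl]benzene | COCOc1cc(/C=C/c2ccccc2)cc(OCOC)c1CC=C(C)C
F10 | step 4 | 2-(3-methylbut-2-enyl)-5-[(E)-styryl]benzene-1,3-diol | CC(C)=CCc1c(O)cc(/C=C/c2ccccc2)cc1O
F11 | step 10 | (3S,4S)-3-hydroxy-2,2-dimethyl-8-(3-methylbut-2-enyl)-4-(phenylselanyl)-5-[(E)-styryl]chroman-7-yl pivalate | CC(C)=CCc1c(OC(=O)C(C)(C)C)cc(/C=C/c2ccccc2)c2c1OC(C)(C)[C@H](O)[C@H]2[Se]c1ccccc1
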